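Instead of building the flask from the constants of the single steps, I read one ratio straight off the runs. I divide intermediate C by intermediate A, then by the partner charged. In blue at 80.0 s this gives 0.967 M⁻¹, in red at 80.0 s 1.01 M⁻¹. Their mean is 0.986 M⁻¹, which I carry as the late ratio, intermediate C over intermediate A per molar of partner charged, as read at the last reading.

| flask | substrate | partner | remark | time |
|---|---|---|---|---|
| blue | 0.50 M | 0.86 M | run made earlier |  |
| red | 0.50 M | 1.5 M | run made earlier |  |
| birch | 0.50 M | 1.40 M |  | 2.5 min |
| alder | 0.50 M | 0.550 M |  | 2.5 min |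

| run | time / s | product / % | intermediate C / % | intermediate B / % | intermediate A / % | substrate / % |
|---|---|---|---|---|---|---|
| blue | 10.0 | 0.5 | 4.4 | 0.1 | 8.6 | 83.1 |
| blue | 20.0 | 0.2 | 10.4 | 1.9 | 16.6 | 69.5 |
| blue | 40.0 | 0 | 19.1 | 4.2 | 23.3 | 50.9 |
| blue | 50.0 | 0 | 21.1 | 4.6 | 25.2 | 45.4 |
| blue | 80.0 | 2.2 | 24.7 | 7.5 | 29.7 | 30.0 |
| red | 15.0 | 0 | 16.3 | 0.4 | 12.4 | 71.0 |
| red | 30.0 | 0 | 24.2 | 1.5 | 20.7 | 51.9 |
| red | 50.0 | 0 | 32.5 | 4.7 | 22.5 | 36.0 |
| red | 60.0 | 0 | 35.9 | 6.2 | 24.9 | 32.4 |
| red | 80.0 | 0.5 | 37.7 | 7.6 | 25.0 | 23.5 |

(each reading ± 1 percentage point)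

1. which of these there is most of at the end, counted by the substrate in it, birch (intermediate C / intermediate B / intermediate A / substrate)
2. which of these there is most of at the end, counted by the substrate in it, alder (intermediate C / intermediate B / intermediate A / substrate)
3. how much there is at the end of the one of these that leads, in percent of the substrate charged: birch
4. how much there is at the end of the one of these that leads, in percent of the substrate charged: alder

The second way to the same number is the early readings, which give a selectivity factor: 0.728 M⁻¹ in blue at 20.0 s and 0.779 M⁻¹ in red at 30.0 s. The two ways part, so this ratio is no constant: in red it reads higher at 80.0 s than at 30.0 s. For a flask read at 2.5 min the early figure is the one that cheats, as it was read further from that time. Late in red the ratio goes from 0.963 M⁻¹ at 50.0 s to 1.01 M⁻¹ at 80.0 s, and with 1 percentage point of scatter on each reading I can't tell whether it still climbs. So I hold the late ratio out to 2.5 min as an assumption, not as a finding.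

It gives intermediate C over intermediate A as 1.38 in birch and 0.542 in alder. Together the two hold 62.7 % in red and 54.4 % in blue at the last reading. Dividing those totals gives intermediate C at 36.4 % in birch and intermediate A at 35.3 % in alder. I take both as estimates on the low side, since red's total at its last reading stood above its 55.0 % of 50.0 s.

The forecast says intermediate C at 36 % for birch and intermediate A at 30 % for alder, where “partner is scarce”, so my alder figure stands higher.

The flasks give intermediate C at 40.8 % in birch and intermediate A at 36.5 % in alder.

    substrate ⇌ intermediate A (K = 3.21, k = 0.0108 s⁻¹)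
    intermediate A ⇌ intermediate B (K = 0.530, k = 0.0119 s⁻¹)
    substrate + partner ⇌ intermediate C (K = 4.55 M⁻¹, k = 0.00879 M⁻¹ s⁻¹)
    partner + intermediate B ⇌ intermediate D (K = 0.658 M⁻¹, k = 0.0156 M⁻¹ s⁻¹)
    partner + intermediate B ⇌ intermediate E (K = 72.3 M⁻¹, k = 0.0108 M⁻¹ s⁻¹)
    intermediate D ⇌ product (K = 4.70, k = 0.00866 s⁻¹)
    partner ⇌ dormant form (K = 2.60, k = 0.00329 s⁻¹)

The ratio itself comes out at 0.542 in alder, against my 0.542, and at 1.67 in birch, against my 1.38. In alder the step between substrate and intermediate A relaxes with a half-life of 0.816 min, shorter than the 2.27 min of the step to intermediate C, so 2.5 min holds 3.06 of the first and 1.10 of the second.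

For the neighbour of alder charged with 0.33 M of partner, the late ratio gives 0.325. That flask holds 12.6 % of intermediate C and 40.8 % of intermediate A, a ratio of 0.308.

The readings come from a simulation from invented constants, and the scatter is random.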